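**Retrosynthetic overview**

1. Cudraphenone A is ring A (3-hydroxy-2-prenylphenyl) – C=O – ring B (a resorcinol, numbered here C-1 at the ketone, OH at C-2, pyran oxygen at C-4, pyran carbon at C-5). The only ring to build is the 2,2-dimethyl-2H-pyran fused at O-4/C-5.
2. Disconnections: (a) the pyran ring at the aryl C-5–CH bond and the O-4–CMe2 bond, which gives prenal as the five-carbon unit; (b) the C-1–C(=O) bond, which gives the Weinreb amide of ring A. Both cuts lead back to one arene, 4,6-dibromoresorcinol as its bis-MOM ether.
3. Enabling feature: C-1 and C-5 of ring B are the two positions that are each ortho to one phenol oxygen and para to the other, so in the dibromide they are symmetry-equivalent C–Br sites that can be lithiated one after the other. The carbinol carbon then attached to C-5 is ortho to O-4 and para to O-2, so it ionises readily to a vinyl ortho-quinone methide whose oxa-6π closure can only engage O-4.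
4. Ring A fragment: 3-bromophenol → MOM ether → lithiation between Br and OMOM with prenylation → Br/Li exchange and carbamoylation.
5. Ring order: rings A and B are bought as arenes; the pyran ring is formed last, in the one-flask key step that also joins the three building blocks and removes all protecting groups.

Key step: step 5

Remark: the target has no stereocentre and its only ring alkene is cis by constraint, so configuration needs no control; MOM stands for methoxymethyl.

**Route**

Step 1
Reactants: 1 3-bromophenol
Product: 2 1-bromo-3-(methoxymethoxy)benzene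
Conditions: NaH, MOMCl, DMF, 0 °C → rt
Reagents that add atoms: chloromethyl methyl ether (MOMCl), COCCl
Why: Williamson ether synthesis of the sodium phenoxide with a reactive α-chloro ether; the MOM ether serves as the acidifying, coordinating director for step 2 and is cleaved by the acid finish of step 5.

Step 2
Reactants: 2 1-bromo-3-(methoxymethoxy)benzene
Product: 5 1-bromo-3-(methoxymethoxy)-2-(3-methylbut-2-en-1-yl)benzene, via aryllithium 3 (not isolated), via arylcopper 4 (not isolated)
Conditions: LiN(i-Pr)2, THF, −78 °C; CuBr·SMe2 (THF/Me2S solution), −78 °C; prenyl bromide, −78 → 0 °C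
Reagents that add atoms: prenyl bromide (1-bromo-3-methylbut-2-ene), CC(C)=CCBr
Why: Directed ortho-metalation, in which the lithium amide (chosen over an alkyllithium so that no Br/Li exchange occurs) should remove the most acidic ring proton, the one flanked by Br and the MOM ether, after which transmetalation to copper at −78 °C forestalls loss of LiBr and the arylcopper should allylate prenyl bromide at its primary carbon.

Step 3
Reactants: 5 1-bromo-3-(methoxymethoxy)-2-(3-methylbut-2-en-1-yl)benzene
Product: 7 N-methoxy-3-(methoxymethoxy)-N-methyl-2-(3-methylbut-2-en-1-yl)benzamide, via aryllithium 6 (not isolated)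
Conditions: t-BuLi (2 equiv), THF, −78 °C; then cannulated into ClC(O)N(OMe)Me (1.5 equiv), THF, −78 °C
Reagents that add atoms: N-methoxy-N-methylcarbamoyl chloride, CON(C)C(Cl)=O
Why: Bromine–lithium exchange followed by acylation of the aryllithium with a carbamoyl chloride (Weinreb amide synthesis), where inverse addition to excess electrophile at low temperature should prevent a second addition.

Step 4
Reactants: 8 4,6-dibromobenzene-1,3-diol (4,6-dibromoresorcinol)
Product: 9 1,5-dibromo-2,4-bis(methoxymethoxy)benzene
Conditions: NaH (2.4 equiv), MOMCl (2.4 equiv), DMF, 0 °C → rt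
Reagents that add atoms: chloromethyl methyl ether (MOMCl), COCCl
Why: Twofold Williamson etherification; the MOM ethers tolerate and stabilise the ortho-aryllithiums of step 5 and leave under the same acid that triggers the ring closure.

Step 5
Reactants: 9 1,5-dibromo-2,4-bis(methoxymethoxy)benzene; 10 3-methylbut-2-enal (prenal); 7 N-methoxy-3-(methoxymethoxy)-N-methyl-2-(3-methylbut-2-en-1-yl)benzamide
Product: 17 cudraphenone A, via aryllithium 11 (not isolated), via bromo alkoxide 12 (not isolated), via lithio alkoxide 13 (not isolated), via Weinreb adduct 14 (not isolated), via keto alcohol 15 (not isolated), via quinone methide 16 (not isolated)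
Conditions: 9, t-BuLi (2.0 equiv), THF, −78 °C; 10 (1.05 equiv); t-BuLi (2.1 equiv), −78 °C; 7 (0.85 equiv), −78 → −30 °C; then MeOH, conc. HCl (to ca. 2 M), 0 → 40 °C, same flask
Reagents that add atoms: none
Why: Two successive bromine–lithium exchanges use the two equivalent C–Br bonds of 9 one at a time: aryllithium 11 adds 1,2 to prenal 10 (the aryl–CH bond of the pyran), the second exchange on alkoxide 12 gives 13, and 13 acylates Weinreb amide 7 to the chelated adduct 14, so that no ketone is present while an organolithium is. Methanolic HCl then releases keto alcohol 15, cleaves the three MOM acetals and ionises the benzylic allylic carbinol, which lies ortho to O-4 and para to O-2 of ring B, to vinyl ortho-quinone methide 16 (or its O-protonated form). The pyran ring closes by thermal disrotatory oxa-6π electrocyclisation of the O=C–C=C–C=C unit of 16, with O-4 bonding to the CMe2 terminus and ring B regaining aromaticity. Closest known reaction types: sequential halogen–lithium exchange and trapping of dibromoarenes, the Weinreb ketone synthesis, and the acid- or heat-induced cyclodehydration of 1-(2-hydroxyaryl)-3-methylbut-2-en-1-ols to 2,2-dimethyl-2H-chromenes. No stereocentre is set: the carbinol centre of 12 to 15 is racemic and disappears, and the ring alkene can only be cis. The step needs the pyran to fuse at C-5/O-4 and not at C-3 between the two oxygens (the site a direct prenal condensation of a 2,4-dihydroxyaryl ketone would be expected to favour); this is secured because the aryl–carbon bond can form only where a bromine stood and only O-4 is ortho to it, while single exchange is secured by the slow second exchange of a bromoaryllithium and by the second equivalent of t-BuLi destroying t-BuBr.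

**Compound list**

1 | 3-bromophenol | Oc1cccc(Br)c1 | starting material
2 | 1-bromo-3-(methoxymethoxy)benzene | COCOc1cccc(Br)c1 | intermediate
3 | [2-bromo-6-(methoxymethoxy)phenyl]lithium (not isolated) | [Li]c1c(Br)cccc1OCOC | intermediate
4 | [2-bromo-6-(methoxymethoxy)phenyl]copper (not isolated) | [Cu]c1c(Br)cccc1OCOC | intermediate
5 | 1-bromo-3-(methoxymethoxy)-2-(3-methylbut-2-en-1-yl)benzene | COCOc1cccc(Br)c1CC=C(C)C | intermediate
6 | [3-(methoxymethoxy)-2-(3-methylbut-2-en-1-yl)phenyl]lithium (not isolated) | [Li]c1cccc(OCOC)c1CC=C(C)C | intermediate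
7 | N-methoxy-3-(methoxymethoxy)-N-methyl-2-(3-methylbut-2-en-1-yl)benzamide | CON(C)C(=O)c1cccc(OCOC)c1CC=C(C)C | intermediate
8 | 4,6-dibromobenzene-1,3-diol (4,6-dibromoresorcinol) | Oc1cc(O)c(Br)cc1Br | starting material
9 | 1,5-dibromo-2,4-bis(methoxymethoxy)benzene | COCOc1cc(OCOC)c(Br)cc1Br | intermediate
10 | 3-methylbut-2-enal (prenal) | CC(C)=CC=O | starting material
11 | [5-bromo-2,4-bis(methoxymethoxy)phenyl]lithium (not isolated) | [Li]c1cc(Br)c(OCOC)cc1OCOC | intermediate
12 | lithium 1-[5-bromo-2,4-bis(methoxymethoxy)phenyl]-3-methylbut-2-en-1-olate, racemic (not isolated) | [Li]OC(C=C(C)C)c1cc(Br)c(OCOC)cc1OCOC | intermediate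
13 | lithium 1-[5-lithio-2,4-bis(methoxymethoxy)phenyl]-3-methylbut-2-en-1-olate, racemic (not isolated) | [Li]OC(C=C(C)C)c1cc([Li])c(OCOC)cc1OCOC | intermediate
14 | dilithium tetrahedral adduct of 13 and 7 (N-methoxy-N-methyl hemiaminal alkoxide, mixture of diastereomers, not isolated) | [Li]OC(C=C(C)C)c1cc(C(O[Li])(N(C)OC)c2cccc(OCOC)c2CC=C(C)C)c(OCOC)cc1OCOC | intermediate
15 | [5-(1-hydroxy-3-methylbut-2-en-1-yl)-2,4-bis(methoxymethoxy)phenyl][3-(methoxymethoxy)-2-(3-methylbut-2-en-1-yl)phenyl]methanone, racemic (not isolated) | CC(C)=CCc1c(OCOC)cccc1C(=O)c1cc(C(O)C=C(C)C)c(OCOC)cc1OCOC | intermediate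
16 | (6Z)-3-hydroxy-4-[3-hydroxy-2-(3-methylbut-2-en-1-yl)benzoyl]-6-(3-methylbut-2-en-1-ylidene)cyclohexa-2,4-dien-1-one (reactive Z form shown; the alkylidene geometry equilibrates through the protonated form; not isolated) | CC(C)=C/C=C1/C=C(C(=O)c2cccc(O)c2CC=C(C)C)C(O)=CC1=O | intermediate
17 | cudraphenone A, (7-hydroxy-2,2-dimethyl-2H-chromen-6-yl)[3-hydroxy-2-(3-methylbut-2-en-1-yl)phenyl]methanone | CC(C)=CCc1c(O)cccc1C(=O)c1cc2c(cc1O)OC(C)(C)C=C2 | target

**Step count and risks**

Total step count: 5. Longest linear sequence: 4 steps (steps 1, 2, 3 and 5, from 3-bromophenol).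

Steps most likely to fail:

1. Step 5. What may go wrong: incomplete or twofold bromine–lithium exchange; proton transfer from the C-3–H between the two MOM ethers to aryllithium 13 during the slow acylation by the ortho-substituted amide 7; and acid-induced addition of methanol or hydrogen chloride to the prenyl and pyran alkenes (or closure of the ring A phenol onto its prenyl group) during the threefold MOM cleavage. Fallback, setting out from 9 and 7: a single exchange of 9 (t-BuLi, 2.0 equiv, THF, −78 °C), acylation with 7 and a neutral aqueous quench would give [5-bromo-2,4-bis(methoxymethoxy)phenyl][3-(methoxymethoxy)-2-(3-methylbut-2-en-1-yl)phenyl]methanone F1, so the ketone is made in a simple, isolated operation. A Heck reaction of F1 with 2-methylbut-3-en-2-ol (Pd(OAc)2, P(o-tol)3, Et3N, DMF, 100 °C), which tolerates the ketone, would give [5-[(E)-3-hydroxy-3-methylbut-1-en-1-yl]-2,4-bis(methoxymethoxy)phenyl][3-(methoxymethoxy)-2-(3-methylbut-2-en-1-yl)phenyl]methanone F2. Methanolic HCl would then remove the MOM groups and ionise the tertiary allylic alcohol of F2 to the same cation and quinone methide 16, and the route comes back at 17.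

2. Step 2. What may go wrong: loss of LiBr from aryllithium 3 to an aryne before transmetalation is complete, or allylation at the tertiary terminus of prenyl bromide (SN2′ attack) giving the 1,1-dimethylallyl isomer. Fallback, setting out from 2: lithiation as before and an immediate iodine quench at −78 °C would give 1-bromo-2-iodo-3-(methoxymethoxy)benzene F3. An iodine-selective Suzuki–Miyaura coupling of F3 with 3-methylbut-2-en-1-ylboronic acid pinacol ester (Pd(OAc)2, a bulky biaryl dialkylphosphine, K3PO4, THF/H2O, 40 °C, ligand chosen for coupling at the unsubstituted allyl terminus) would come back to the route at 5.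

3. Step 3. What may go wrong: a second addition of aryllithium 6 to the freshly formed amide (symmetrical diaryl ketone), or quenching of 6 by proton transfer from the doubly activated benzylic allylic CH2. Fallback, setting out from 5: exchange (t-BuLi, THF, −78 °C) and a CO2 quench would give 3-(methoxymethoxy)-2-(3-methylbut-2-en-1-yl)benzoic acid F4. Amide coupling of F4 with MeNHOMe·HCl (EDC·HCl, HOBt, i-Pr2NEt, CH2Cl2) would come back to the route at 7.

**Further compounds**

F1 | step 5 | [5-bromo-2,4-bis(methoxymethoxy)phenyl][3-(methoxymethoxy)-2-(3-methylbut-2-en-1-yl)phenyl]methanone | CC(C)=CCc1c(OCOC)cccc1C(=O)c1cc(Br)c(OCOC)cc1OCOC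
F2 | step 5 | [5-[(E)-3-hydroxy-3-methylbut-1-en-1-yl]-2,4-bis(methoxymethoxy)phenyl][3-(methoxymethoxy)-2-(3-methylbut-2-en-1-yl)phenyl]methanone | CC(C)=CCc1c(OCOC)cccc1C(=O)c1cc(/C=C/C(C)(C)O)c(OCOC)cc1OCOC
F3 | step 2 | 1-bromo-2-iodo-3-(methoxymethoxy)benzene | COCOc1cccc(Br)c1I
F4 | step 3 | 3-(methoxymethoxy)-2-(3-methylbut-2-en-1-yl)benzoic acid | CC(C)=CCc1c(OCOC)cccc1C(=O)O
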